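## Structural features

Compound 20 is a 3,3a,4,5-tetrahydrobenzofuran-6(2H)-one. Ring A (O1–C2–C3–C3a–C7a, a dihydrofuran) and ring B (C3a–C4–C5–C6–C7–C7a, a cyclohexenone) share the C3a–C7a bond, and O1–C7a=C7–C6=O is a vinylogous ester whose α-carbon C7 carries a methoxy group. C2 bears methyl, C3 bears 3,4,5-trimethoxyphenyl, the ring-fusion carbon C3a is quaternary and bears allyl, and C5 bears methoxy. C2 (R), C3 (S) and C3a (S) are contiguous around ring A, with methyl and aryl trans and aryl and allyl cis. C5 (S) is separated from them by C4, its methoxy group is trans to allyl, and it is epimerisable because it is α to the C6 ketone. The fragile groups are the terminal alkene (no hydrogenation, peracids or radical oxidants), the vinylogous ester (aqueous acid, hard nucleophiles), the α-methoxy ketone and the electron-rich arene. The real difficulty is the all-carbon quaternary centre C3a beside the benzylic centre C3, with allyl on the same face as aryl: an enolate at C3a that is allylated last would place allyl anti to aryl. The key step uses the fact that ring A, with C7a as carbonyl, is a γ-lactone in which C3a is the α-carbon, C3 the β-carbon and C2 the γ-carbon; C3–aryl and C3a–C4 are then the two bonds of a conjugate addition with enolate capture on an α-allyl butenolide, and ring B follows by acylation of C7 on C7a.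

## Logic of the disconnections

20 to 19: the O–CH3 bond at C5 is cut. Etherification is left to the end so that no earlier base-mediated step has to carry an α-alkoxy ketone stereocentre. The forward step must methylate a ketol without a free enolate; since C5 is α to C6 and the wanted epimer is pseudo-equatorial, a thermodynamic correction remains available.

19 to 18: the C5–O bond is cut. C3a is quaternary, so C5 holds the only acidic hydrogens of 18 and an electrophilic oxygen can be delivered there without regiochemical doubt. One stereocentre is removed. The forward step must bring oxygen to the face opposite the allyl group and must leave the terminal alkene alone.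

18 to 16 (through 17): the enol ether bond O1–C7a and then the C7–C7a bond are cut. The vinylogous ester is the cyclodehydrated form of a 1,3-dione carrying the C2 hydroxyl, and that dione is the Claisen product of a ketone enolate with a lactone whose ring oxygen is already O1. Ring B disappears and a monocyclic lactone with three contiguous centres remains. The forward step needs enolisation toward C7 (the C5 enolate can only give a four-membered ring), acylation at a carbonyl next to a quaternary carbon, and acid closure onto C7a and not C6.

16 to 7, 13 and 11 (through 15 and 14): the C3–aryl bond and the C3a–C4 bond are cut. These are the β- and α-bonds of the lactone, and both form anti to the neighbouring substituent on a five-membered ring. Because allyl already sits on C3a, attaching C4 last places allyl cis to aryl. Three simple components result, and two stereocentres are derived from the single centre at C2. The forward step needs 1,4-selectivity, two facial selections and tolerance of the polymerisable 11.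

7 to 5 and 6: the C3a–allyl bond is cut. Allyl is attached to a ring that already contains the C3=C3a alkene, so the position of that alkene is never in question. The other order, allylation of the saturated lactone and then syn elimination, is avoided because the elimination would have to choose between the ring hydrogens on C3 and the doubly activated allylic hydrogens of the side chain. The forward step needs neutral coupling conditions that neither epimerise C2 nor move the allyl double bond.

5 to 3 to 1 (through 4 and 2): the C3a–Br bond is cut, and then the C3=C3a double bond is traced to the saturated lactone. In 2 only the ring carries β-hydrogens, so the elimination is unambiguous. The forward steps must not expose C2–H to base for long.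

11 to 9 and 10, and 9 to 8: the C6–vinyl bond and the amide C–N bond are cut. A chelated amide adduct stops the addition at the ketone stage. The forward step must keep the released amine away from the enone.

13 to 12: the C–Mg bond is cut. The forward step is a routine magnesium insertion.

## Other disconnections considered

Alternative 1: The cut is C3a–C7a. Ring B would be assembled from a four-carbon squaric acid unit (C5, C6, C7, C7a) and a trisubstituted alkenyl unit (C4 and C3a with allyl and the C3/C2 chain), joined in cyclobutenone A1. On heating, the four-membered ring should open to a conjugated ketene whose carbon C7a closes onto the fully substituted alkene terminus C3a in a six-electron electrocyclisation; tautomerisation of the enol would give ene-dione A2.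
- In favour: ring B and the quaternary centre arise in one reagent-free thermal step, and the two halves are joined by a simple carbonyl addition. Oxygen is present at C5, C6, C7 and C7a from the start, so no late enolate oxidation is needed; on the C5 oxidation level this plan is the better one.
- Against: C3a becomes stereogenic in the electrocyclisation under the influence of the acyclic C3 centre alone, which must select the helical sense of the open-chain ketene. The chosen plan builds C3a on a five-membered ring where the neighbouring aryl group shields one face.
- Structure: the alkenyl half must be made enantiopure with C2/C3 anti by a separate sequence, whereas the chosen plan derives both centres from one chiral-pool centre. A2 has its oxygens one position out of register (ketone at C5, enol ether at C6), so reduction at C5, methylation, desilylation and acid transposition of the vinylogous ester must follow.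
- Mechanism and step economy: closing ring A by attack of the C2 hydroxyl on C7a is the same operation in both plans, so they are equal there. The overall count is judged similar once the alkenyl half is included; the ring-forming step is cleaner here, but control of C3a is weaker.

Alternative 2: The cut is C3–C3a. In ether A3, mild acid should ionise the benzylic alcohol, helped by the para-hydroxyl, to quinone methide A4. The ring B phenol would then attack C3 through its para carbon C3a, which already bears allyl, closing ring A and giving the dearomatised dienone A5.
- In favour: the plan follows the likely biogenesis, and A3 comes from two phenols and a three-carbon unit in few operations. Ring A, the quaternary centre and both ring B methoxy groups are present after one step, so in step count and in having the C5 oxygen from the outset this plan is the better one. The trans C2/C3 relationship should follow from methyl and aryl avoiding each other in the five-membered transition state, which is as reliable as in the chosen route (equal).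
- Against: the allyl/aryl cis relationship depends on which faces of two planar partners meet, with no rigid control element. Attack through oxygen or through other ring positions can compete. 4-Allylcyclohexadienones are prone to acid-induced allyl migration and rearomatisation, so A5 would have to survive the conditions of its formation.
- Structure: A5 is at the wrong oxidation level. The C4=C5 bond must be reduced in the presence of the allyl group and the vinylogous ester, C5 must be set by protonation, and the phenol must be methylated.
- Mechanism: this is a reversible cationic closure under loose control, against two irreversible anionic bond formations under ring control in the chosen plan.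

Alternative 3: The cuts are C2–CH3 and C3–aryl, both made across the alkene of (Z)-alkenylboronate A6, which carries a preformed quaternary C3a in a cyclohexa-1,4-diene. Methyllithium would add to boron, and the divalent arylpalladium triflate formed from A7 (Pd(OAc)2, a MandyPhos ligand) should induce migration of methyl from boron to C2 while aryl is delivered to C3 on the opposite face, giving boronate A8. Stereoretentive oxidation of the C–B bond would reveal the C2 hydroxyl.
- In favour: two C–C bonds and two stereocentres are formed in one catalytic step. The anti relationship follows stereospecifically from the Z geometry, which is as secure as the substrate-controlled anti addition of the chosen route (equal). The absolute sense is set by the ligand and the aryl group can be varied freely, so in modularity this plan is the better one.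
- Against: C3 is neopentylic to C3a, so the metal-induced shift would take place at a very hindered alkene. Three other alkenes (allyl and two ring double bonds, one an enol ether) can compete for the arylpalladium species. C3a must be made enantioselectively beforehand, and the catalyst must then act in the matched sense.
- Structure and step economy: A8 is far from 20. C–B oxidation, closure of ring A by enol ether exchange at C7a, oxidation of C6 to the ketone and introduction of the C5 methoxy group all remain, which makes the route clearly longer than the chosen one.
- Mechanism: catalyst control in a crowded setting, against the innate facial preferences of five-membered rings in the chosen plan.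

Key step: step 7

Assumption: (R)-γ-valerolactone of high enantiomeric purity is the only source of chirality. Free-standing atom labels (O1, C2, C3, C3a, C4–C7, C7a) always mean the positions of 20, while locants inside names follow each compound's own nomenclature. The trans (pseudo-equatorial) C5 methoxy epimer is taken to be the more stable one.

## Route

Step 1
Reactants: 1 (R)-γ-valerolactone
Product: 3 (R)-5-methylfuran-2(5H)-one, via α-phenylselanyl lactone 2 (not isolated)
Conditions: LiN(i-Pr)2, THF, −78 °C; PhSeBr, −78 °C; then 30 % H2O2, CH2Cl2, 0 °C → rt
Reagents that add atoms: none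
Why: α-Selenenylation of the lithium enolate followed by selenoxide syn-elimination; in 2 the only β-hydrogens are on the ring carbon C3, so the alkene can form in one position only, and C2 takes no part.

Step 2
Reactants: 3 (R)-5-methylfuran-2(5H)-one
Product: 5 (R)-3-bromo-5-methylfuran-2(5H)-one, via trans-3,4-dibromo lactone 4 (not isolated)
Conditions: Br2, CH2Cl2, 0 °C; then Et3N, 0 °C, short contact
Reagents that add atoms: bromine, BrBr
Why: Anti-addition of bromine across C3=C3a, then amine-induced loss of HBr in which the acidic C3a–H and the C3 bromide depart (E1cB-like), leaving bromine on C3a; cold, brief exposure to the amine is meant to keep C2 from epimerising through the 2-oxidofuran.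

Step 3
Reactants: 5 (R)-3-bromo-5-methylfuran-2(5H)-one; 6 allyltributylstannane
Product: 7 (R)-3-allyl-5-methylfuran-2(5H)-one
Conditions: Pd2(dba)3 (2.5 mol %), P(2-furyl)3 (10 mol %), toluene, 60 °C; aq. KF work-up
Reagents that add atoms: none
Why: Stille coupling: zerovalent palladium inserts into the C3a–Br bond, allyl passes from tin to palladium and reductive elimination forms the sp2–sp3 bond; the base-free medium leaves C2 untouched, and the ring alkene is already fixed in position.

Step 4
Reactants: 8 methoxyacetyl chloride
Product: 9 N,2-dimethoxy-N-methylacetamide
Conditions: MeNH(OMe)·HCl, Et3N (2.2 equiv), CH2Cl2, 0 °C → rt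
Reagents that add atoms: N,O-dimethylhydroxylamine hydrochloride, CNOC.Cl
Why: N-Acylation of the hydroxylamine by the acid chloride (Weinreb amide formation).

Step 5
Reactants: 9 N,2-dimethoxy-N-methylacetamide; 10 vinylmagnesium bromide
Product: 11 1-methoxybut-3-en-2-one
Conditions: THF, −78 → 0 °C; inverse quench into cold 2 M HCl; distil with BHT, use fresh
Reagents that add atoms: none
Why: Weinreb ketone synthesis: the magnesium-chelated tetrahedral adduct persists until the quench, so only one vinyl group adds; pouring into cold acid keeps the released amine protonated and prevents its conjugate addition to 11.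

Step 6
Reactants: 12 5-bromo-1,2,3-trimethoxybenzene
Product: 13 3,4,5-trimethoxyphenylmagnesium bromide
Conditions: Mg turnings, I2 (cat.), THF, 40–65 °C; titrate
Reagents that add atoms: magnesium, [Mg]
Why: Grignard formation by insertion of magnesium into the aryl–bromine bond; the methoxy groups are inert.

Step 7
Reactants: 7 (R)-3-allyl-5-methylfuran-2(5H)-one; 13 3,4,5-trimethoxyphenylmagnesium bromide; 11 1-methoxybut-3-en-2-one
Product: 16 (3R,4S,5R)-3-allyl-3-(4-methoxy-3-oxobutyl)-5-methyl-4-(3,4,5-trimethoxyphenyl)dihydrofuran-2(3H)-one, via silyl ketene acetal 14 (not isolated), via silyl enol ether 15 (not isolated)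
Conditions: 13 (1.2 equiv), CuBr·SMe2 (10 mol %), Me3SiCl (2 equiv), THF, −78 → −40 °C; concentrate, pentane, filter under argon; 11 (1.5 equiv), Me3SiOTf (10 mol %), CH2Cl2, −78 °C; then 1 M HCl, THF, 0 °C
Reagents that add atoms: none
Why: The Grignard reagent and catalytic CuBr·SMe2 form an arylcopper species (copper monovalent) that complexes the C3=C3a alkene of 7 on the face opposite the C2 methyl group; transfer of aryl to C3 through a trivalent-copper adduct is made irreversible by O-silylation with Me3SiCl, which gives ketene acetal 14 and returns copper to the cycle. Once the magnesium salts are removed, Me3SiOTf silylates the carbonyl oxygen of 11 and the resulting silyloxyallyl cation is attacked at its terminal CH2 (C4) by C3a of 14 through an open transition state (Mukaiyama–Michael addition); the silyl group ends on the enone oxygen in 15, the catalyst is regenerated, and dilute acid hydrolyses 15 to 16. The closest known reaction type is the three-component coupling of butenolides and cyclopentenones, in which a copper-mediated conjugate addition is followed by capture of the enolate or its silyl ketene acetal by a carbon electrophile. No ring is closed; ring A is carried as the γ-lactone and ring B is left for step 8. The C3 stereocentre is controlled by the existing C2 centre, the aryl group adding anti to the methyl group on the adjacent carbon as is usual for 5-substituted butenolides. The C3a stereocentre is controlled by the new C3 aryl group, which blocks one face of the planar ketene acetal so that C4 is attached anti to it; allyl is already on C3a and therefore ends cis to aryl. The step needs 1,4- and not 1,2-addition of the Grignard reagent (secured by copper catalysis with Me3SiCl at low temperature), C- and not O-attack of 14 together with conjugate and not carbonyl addition to 11 (secured by the unhindered β-CH2 of 11 and the bulk of the tetrasubstituted ketene acetal), and addition and not polymerisation of 11 (secured by catalytic Lewis acid at −78 °C with no free metal enolate present).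

Step 8
Reactants: 16 (3R,4S,5R)-3-allyl-3-(4-methoxy-3-oxobutyl)-5-methyl-4-(3,4,5-trimethoxyphenyl)dihydrofuran-2(3H)-one
Product: 18 (2R,3S,3aR)-3a-allyl-7-methoxy-2-methyl-3-(3,4,5-trimethoxyphenyl)-3,3a,4,5-tetrahydrobenzofuran-6(2H)-one, via hydroxy dione 17 (not isolated)
Conditions: KOt-Bu (2.2 equiv), THF, 0 °C → rt; then p-TsOH·H2O (3 equiv), toluene, 60 °C
Reagents that add atoms: none
Why: Dieckmann-type (intramolecular Claisen) condensation: only the C7 enolate can reach the lactone carbonyl C7a through a six-membered transition state (6-exo-trig), and deprotonation of the 2-methoxy-1,3-dione 17 drives the reversible acylation, as in the Michael–Claisen route to 4,4-disubstituted cyclohexane-1,3-diones. Acid then lets the freed C2 hydroxyl add to C7a (5-exo-trig) and water is lost toward C7 to give the vinylogous ester; C2, C3 and C3a are not enolisable and keep their configuration.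

Step 9
Reactants: 18 (2R,3S,3aR)-3a-allyl-7-methoxy-2-methyl-3-(3,4,5-trimethoxyphenyl)-3,3a,4,5-tetrahydrobenzofuran-6(2H)-one
Product: 19 (2R,3S,3aS,5S)-3a-allyl-5-hydroxy-7-methoxy-2-methyl-3-(3,4,5-trimethoxyphenyl)-3,3a,4,5-tetrahydrobenzofuran-6(2H)-one
Conditions: KN(SiMe3)2, THF, −78 °C; 2-(phenylsulfonyl)-3-phenyloxaziridine, −78 °C; sat. NH4Cl
Reagents that add atoms: 2-(phenylsulfonyl)-3-phenyloxaziridine, O=S(=O)(N1OC1c1ccccc1)c1ccccc1
Why: Enolate hydroxylation (Davis oxidation): with C3a quaternary, C5 carries the only acidic hydrogens, and the cross-conjugated dienolate accepts oxygen at C5 from the N-sulfonyloxaziridine. The pseudo-axial allyl group on C3a and the cis aryl group on C3 shield one face, so oxygen should enter trans to allyl, which is also the pseudo-equatorial, more stable arrangement.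

Step 10
Reactants: 19 (2R,3S,3aS,5S)-3a-allyl-5-hydroxy-7-methoxy-2-methyl-3-(3,4,5-trimethoxyphenyl)-3,3a,4,5-tetrahydrobenzofuran-6(2H)-one
Product: 20 (2R,3S,3aS,5S)-3a-allyl-5,7-dimethoxy-2-methyl-3-(3,4,5-trimethoxyphenyl)-3,3a,4,5-tetrahydrobenzofuran-6(2H)-one
Conditions: MeI, Ag2O, 4 Å MS, CH2Cl2, rt → 40 °C, dark
Reagents that add atoms: iodomethane, CI
Why: Purdie methylation (Ag2O-assisted SN2 on iodomethane) etherifies the ketol without a free enolate. C5 is α to the ketone and the wanted epimer, with methoxy pseudo-equatorial and away from the axial allyl group, is the thermodynamic one, so any epimerisation should converge on 20 (brief DBU treatment if required).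

## Compound list

1 | (R)-γ-valerolactone [(5R)-5-methyldihydrofuran-2(3H)-one] | C[C@H]1OC(=O)CC1 | starting material
2 | (5R)-5-methyl-3-(phenylselanyl)dihydrofuran-2(3H)-one (C3 epimers, formed in the flask) | C[C@H]1OC(=O)C([Se]c2ccccc2)C1 | intermediate
3 | (R)-5-methylfuran-2(5H)-one | C[C@H]1OC(=O)C=C1 | intermediate
4 | (5R)-3,4-dibromo-5-methyldihydrofuran-2(3H)-one (3,4-trans, formed in the flask) | C[C@H]1OC(=O)C(Br)C1Br | intermediate
5 | (R)-3-bromo-5-methylfuran-2(5H)-one | C[C@H]1OC(=O)C(Br)=C1 | intermediate
6 | allyltributylstannane | C=CC[Sn](CCCC)(CCCC)CCCC | starting material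
7 | (R)-3-allyl-5-methylfuran-2(5H)-one | C[C@H]1OC(=O)C(CC=C)=C1 | intermediate
8 | methoxyacetyl chloride | COCC(=O)Cl | starting material
9 | N,2-dimethoxy-N-methylacetamide | COCC(=O)N(C)OC | intermediate
10 | vinylmagnesium bromide | C=C[Mg]Br | starting material
11 | 1-methoxybut-3-en-2-one | COCC(=O)C=C | intermediate
12 | 5-bromo-1,2,3-trimethoxybenzene | COc1cc(Br)cc(OC)c1OC | starting material
13 | 3,4,5-trimethoxyphenylmagnesium bromide | COc1cc([Mg]Br)cc(OC)c1OC | intermediate
14 | {[(4S,5R)-3-allyl-5-methyl-4-(3,4,5-trimethoxyphenyl)-4,5-dihydrofuran-2-yl]oxy}trimethylsilane (formed in the flask) | C=CCC1=C(O[Si](C)(C)C)O[C@H](C)[C@H]1c1cc(OC)c(OC)c(OC)c1 | intermediate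
15 | (3S,4S,5R)-3-allyl-3-[4-methoxy-3-(trimethylsilyloxy)but-2-en-1-yl]-5-methyl-4-(3,4,5-trimethoxyphenyl)dihydrofuran-2(3H)-one (enol ether geometry not defined, formed in the flask) | C=CC[C@@]1(CC=C(COC)O[Si](C)(C)C)C(=O)O[C@H](C)[C@H]1c1cc(OC)c(OC)c(OC)c1 | intermediate
16 | (3R,4S,5R)-3-allyl-3-(4-methoxy-3-oxobutyl)-5-methyl-4-(3,4,5-trimethoxyphenyl)dihydrofuran-2(3H)-one | C=CC[C@@]1(CCC(=O)COC)C(=O)O[C@H](C)[C@H]1c1cc(OC)c(OC)c(OC)c1 | intermediate
17 | (4R)-4-allyl-4-[(1S,2R)-2-hydroxy-1-(3,4,5-trimethoxyphenyl)propyl]-2-methoxycyclohexane-1,3-dione (C2 of the ring enolised, formed in the flask) | C=CC[C@]1(CCC(=O)C(OC)C1=O)[C@H](c1cc(OC)c(OC)c(OC)c1)[C@@H](C)O | intermediate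
18 | (2R,3S,3aR)-3a-allyl-7-methoxy-2-methyl-3-(3,4,5-trimethoxyphenyl)-3,3a,4,5-tetrahydrobenzofuran-6(2H)-one | C=CC[C@@]12CCC(=O)C(OC)=C1O[C@H](C)[C@H]2c1cc(OC)c(OC)c(OC)c1 | intermediate
19 | (2R,3S,3aS,5S)-3a-allyl-5-hydroxy-7-methoxy-2-methyl-3-(3,4,5-trimethoxyphenyl)-3,3a,4,5-tetrahydrobenzofuran-6(2H)-one | C=CC[C@@]12C[C@H](O)C(=O)C(OC)=C1O[C@H](C)[C@H]2c1cc(OC)c(OC)c(OC)c1 | intermediate
20 | (2R,3S,3aS,5S)-3a-allyl-5,7-dimethoxy-2-methyl-3-(3,4,5-trimethoxyphenyl)-3,3a,4,5-tetrahydrobenzofuran-6(2H)-one | C=CC[C@@]12C[C@H](OC)C(=O)C(OC)=C1O[C@H](C)[C@H]2c1cc(OC)c(OC)c(OC)c1 | target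

## Step count and least certain steps

Total: 10 steps. Longest linear sequence: 7 steps (steps 1, 2, 3, 7, 8, 9, 10); steps 4–5 and step 6 are side branches that join at step 7.

Step 7 (key step). The most likely failure is loss of the ketene acetal by protodesilylation, or its consumption in oligomerisation of the vinyl ketone, before the C3a–C4 bond forms; a looser ionic pathway could also erode facial selectivity at the quaternary carbon. The cause is that a hindered tetrasubstituted nucleophile must be matched with a small, very reactive acceptor in the presence of residual salts. The fallback sets out from 7 and comes back at 16, and replaces the conjugate addition to the enone by an SN2 alkylation. The copper-catalysed arylation is run alone and quenched with NH4Cl to give the lactone (4R,5R)-3-allyl-5-methyl-4-(3,4,5-trimethoxyphenyl)dihydrofuran-2(3H)-one F1. Separately, 11 is converted with Me3SiI and ethane-1,2-diol into 2-(2-iodoethyl)-2-(methoxymethyl)-1,3-dioxolane F2. The lithium enolate of F1 (LiN(i-Pr)2, THF/DMPU, −78 °C) is alkylated by F2, again anti to the aryl group, to give (3R,4S,5R)-3-allyl-3-{2-[2-(methoxymethyl)-1,3-dioxolan-2-yl]ethyl}-5-methyl-4-(3,4,5-trimethoxyphenyl)dihydrofuran-2(3H)-one F3, and dilute aqueous acid removes the dioxolane to return 16.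

Step 8. The most likely failure is stalling of the enolate acylation at the lactone carbonyl, which is neopentylic, while the methoxymethyl ketone condenses with itself; reversal of the acylation by the tethered alkoxide is the second concern. The fallback sets out from 16 and comes back at 18, and opens ring A first so that an irreversible acyl donor can be used. Saponification (LiOH, THF/H2O), silylation of the dried salt (t-BuMe2SiCl, imidazole, DMF) and selective cleavage of the silyl ester (K2CO3, MeOH/H2O) give (2R)-2-allyl-2-[(1S,2R)-2-(tert-butyldimethylsilyloxy)-1-(3,4,5-trimethoxyphenyl)propyl]-6-methoxy-5-oxohexanoic acid F4. Activation with 1,1'-carbonyldiimidazole and treatment with LiN(SiMe3)2 (THF, −78 → 0 °C) close ring B by C-acylation of the C7 enolate; any enol lactone from O-acylation is expected to rearrange to the same dione under the basic conditions. The product is (4R)-4-allyl-4-[(1S,2R)-2-(tert-butyldimethylsilyloxy)-1-(3,4,5-trimethoxyphenyl)propyl]-2-methoxycyclohexane-1,3-dione F5. p-TsOH in methanol then removes the silyl group and the cyclodehydration of step 8 gives 18.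

Step 9. The most likely failure is poor facial selectivity in the oxygen transfer, because the two faces of the nearly planar dienolate differ only through the allyl and aryl groups two atoms away; addition of the enolate to the sulfonylimine by-product is a lesser risk. The fallback sets out from 18 and comes back at 20, and replaces kinetic facial control by thermodynamic control. If oxygen enters mainly syn to allyl, the product is (2R,3S,3aS,5R)-3a-allyl-5-hydroxy-7-methoxy-2-methyl-3-(3,4,5-trimethoxyphenyl)-3,3a,4,5-tetrahydrobenzofuran-6(2H)-one F6. It is methylated under the conditions of step 10 to (2R,3S,3aS,5R)-3a-allyl-5,7-dimethoxy-2-methyl-3-(3,4,5-trimethoxyphenyl)-3,3a,4,5-tetrahydrobenzofuran-6(2H)-one F7. F7 is then equilibrated through its enol with DBU in CH2Cl2; the pseudo-equatorial epimer 20 is expected to dominate because it avoids the 1,3-diaxial contact with the C3a allyl group.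

Step 10. The most likely failure is oxidation of the ketol through its enediol by the silver oxide, or slow etherification of a hindered carbinol next to a carbonyl group, with decomposition on prolonged heating. The fallback sets out from 18 and comes back at 20, and makes C5 the electrophile so that no free ketol is handled. The potassium enolate of 18 (KN(SiMe3)2, THF, −78 °C) is brominated with N-bromosuccinimide to (2R,3S,3aS)-3a-allyl-5-bromo-7-methoxy-2-methyl-3-(3,4,5-trimethoxyphenyl)-3,3a,4,5-tetrahydrobenzofuran-6(2H)-one F8. Silver-assisted methanolysis (AgOTf, 2,6-di-tert-butylpyridine, MeOH, 0 °C → rt) replaces bromide by methoxide through an oxyallyl-type cation stabilised by the oxygen substituents on C7 and C7a. The C5 epimers are then equilibrated with DBU as described for step 9 to give 20.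

Step 2. The most likely failure is partial epimerisation at C2 during the dehydrobromination, because the amine can also remove the C2 hydrogen of the bromobutenolide and pass through an achiral 2-oxidofuran. The fallback sets out from 2 and comes back at 5, and removes the amine altogether. Compound 2 is isolated, deprotonated (LiN(i-Pr)2, THF, −78 °C) and brominated with N-bromosuccinimide to (5R)-3-bromo-5-methyl-3-(phenylselanyl)dihydrofuran-2(3H)-one F9. Oxidation with H2O2 at 0 °C and selenoxide syn-elimination toward C3, the only position with β-hydrogens, then gives 5 under non-basic conditions.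

## Further compounds

F1 | step 7 | (4R,5R)-3-allyl-5-methyl-4-(3,4,5-trimethoxyphenyl)dihydrofuran-2(3H)-one (C3 epimers) | C=CCC1C(=O)O[C@H](C)[C@H]1c1cc(OC)c(OC)c(OC)c1
F2 | step 7 | 2-(2-iodoethyl)-2-(methoxymethyl)-1,3-dioxolane | COCC1(CCI)OCCO1
F3 | step 7 | (3R,4S,5R)-3-allyl-3-{2-[2-(methoxymethyl)-1,3-dioxolan-2-yl]ethyl}-5-methyl-4-(3,4,5-trimethoxyphenyl)dihydrofuran-2(3H)-one | C=CC[C@@]1(CCC2(COC)OCCO2)C(=O)O[C@H](C)[C@H]1c1cc(OC)c(OC)c(OC)c1
F4 | step 8 | (2R)-2-allyl-2-[(1S,2R)-2-(tert-butyldimethylsilyloxy)-1-(3,4,5-trimethoxyphenyl)propyl]-6-methoxy-5-oxohexanoic acid | C=CC[C@@](CCC(=O)COC)(C(=O)O)[C@H](c1cc(OC)c(OC)c(OC)c1)[C@@H](C)O[Si](C)(C)C(C)(C)C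
F5 | step 8 | (4R)-4-allyl-4-[(1S,2R)-2-(tert-butyldimethylsilyloxy)-1-(3,4,5-trimethoxyphenyl)propyl]-2-methoxycyclohexane-1,3-dione | C=CC[C@]1(CCC(=O)C(OC)C1=O)[C@H](c1cc(OC)c(OC)c(OC)c1)[C@@H](C)O[Si](C)(C)C(C)(C)C
F6 | step 9 | (2R,3S,3aS,5R)-3a-allyl-5-hydroxy-7-methoxy-2-methyl-3-(3,4,5-trimethoxyphenyl)-3,3a,4,5-tetrahydrobenzofuran-6(2H)-one | C=CC[C@@]12C[C@@H](O)C(=O)C(OC)=C1O[C@H](C)[C@H]2c1cc(OC)c(OC)c(OC)c1
F7 | step 9 | (2R,3S,3aS,5R)-3a-allyl-5,7-dimethoxy-2-methyl-3-(3,4,5-trimethoxyphenyl)-3,3a,4,5-tetrahydrobenzofuran-6(2H)-one | C=CC[C@@]12C[C@@H](OC)C(=O)C(OC)=C1O[C@H](C)[C@H]2c1cc(OC)c(OC)c(OC)c1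
F8 | step 10 | (2R,3S,3aS)-3a-allyl-5-bromo-7-methoxy-2-methyl-3-(3,4,5-trimethoxyphenyl)-3,3a,4,5-tetrahydrobenzofuran-6(2H)-one (C5 epimers) | C=CC[C@@]12CC(Br)C(=O)C(OC)=C1O[C@H](C)[C@H]2c1cc(OC)c(OC)c(OC)c1
F9 | step 2 | (5R)-3-bromo-5-methyl-3-(phenylselanyl)dihydrofuran-2(3H)-one | C[C@H]1OC(=O)C(Br)([Se]c2ccccc2)C1
A1 | alternative 1 | 4-hydroxy-2,3-dimethoxy-4-[(3R,4R)-2-allyl-4-(triethylsilyloxy)-3-(3,4,5-trimethoxyphenyl)pent-1-en-1-yl]cyclobut-2-en-1-one (carbinol centre and alkene geometry not defined) | COC1=C(OC)C(O)(C=C(CC=C)[C@H](c2cc(OC)c(OC)c(OC)c2)[C@@H](C)O[Si](CC)(CC)CC)C1=O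
A2 | alternative 1 | (5S)-5-allyl-2,3-dimethoxy-5-[(1S,2R)-2-(triethylsilyloxy)-1-(3,4,5-trimethoxyphenyl)propyl]cyclohex-2-ene-1,4-dione | C=CC[C@]1(CC(=O)C(OC)=C(OC)C1=O)[C@H](c1cc(OC)c(OC)c(OC)c1)[C@@H](C)O[Si](CC)(CC)CC
A3 | alternative 2 | (2R)-2-(6-allyl-3-hydroxy-2,4-dimethoxyphenoxy)-1-(4-hydroxy-3,5-dimethoxyphenyl)propan-1-ol (carbinol centre not defined) | C=CCc1cc(OC)c(O)c(OC)c1O[C@H](C)C(O)c1cc(OC)c(O)c(OC)c1
A4 | alternative 2 | 4-[(2R)-2-(6-allyl-3-hydroxy-2,4-dimethoxyphenoxy)propylidene]-2,6-dimethoxycyclohexa-2,5-dien-1-one | C=CCc1cc(OC)c(O)c(OC)c1O[C@H](C)C=C1C=C(OC)C(=O)C(OC)=C1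
A5 | alternative 2 | (2R,3S,3aR)-3a-allyl-3-(4-hydroxy-3,5-dimethoxyphenyl)-5,7-dimethoxy-2-methyl-3,3a-dihydrobenzofuran-6(2H)-one | C=CC[C@@]12C=C(OC)C(=O)C(OC)=C1O[C@H](C)[C@H]2c1cc(OC)c(O)c(OC)c1
A6 | alternative 3 | 2-{(Z)-2-[(1R)-1-allyl-2,3-dimethoxycyclohexa-2,5-dien-1-yl]ethenyl}-4,4,5,5-tetramethyl-1,3,2-dioxaborolane | C=CC[C@]1(C=CCC(OC)=C1OC)/C=C\B1OC(C)(C)C(C)(C)O1
A7 | alternative 3 | 3,4,5-trimethoxyphenyl trifluoromethanesulfonate | COc1cc(OS(=O)(=O)C(F)(F)F)cc(OC)c1OC
A8 | alternative 3 | 2-{(1S,2R)-1-[(1S)-1-allyl-2,3-dimethoxycyclohexa-2,5-dien-1-yl]-1-(3,4,5-trimethoxyphenyl)propan-2-yl}-4,4,5,5-tetramethyl-1,3,2-dioxaborolane | C=CC[C@]1(C=CCC(OC)=C1OC)[C@H](c1cc(OC)c(OC)c(OC)c1)[C@@H](C)B1OC(C)(C)C(C)(C)O1
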